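The vessel is a stirred flask of constant volume, and the flasks differ in how their charge goes in.

common to all: time 4.0 min

| charge | substrate | reagent | remark |
|---|---|---|---|
| Thursday's | 0.037 M | 0.0481 M (fed, over 2.5 min) | all else is in the flask from the start; the feed brings no volume worth counting |
| Wednesday's | 0.037 M (fed, over 2.5 min) | 0.0481 M | all else is in the flask from the start; the feed brings no volume worth counting |
| Monday's | 0.037 M | 0.0481 M (fed, over 40 s) | all else is in the flask from the start; the feed brings no volume worth counting |
| Sunday's | 0.037 M | 0.0481 M | everything together at the start |

    substrate + reagent → target, rate k1*[substrate]^0.5*[reagent] (k1 = 0.0087 L⁰·⁵ mol⁻⁰·⁵ s⁻¹)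
    substrate + target → side product (k2 = 0.091 L mol⁻¹ s⁻¹)

- a species is counted by the substrate in it: one side product counts as two
- run time (Thursday's): 4.0 min

* which flask leads in amount of side product, in percent of the substrate charged ("all alike" within 1.5 percentage points) (Thursday's / Wednesday's / Monday's / Sunday's / all alike)
* how much side product is there at the end, in percent of the substrate charged: Thursday's
* how much side product is there at the end, in percent of the substrate charged: Wednesday's
* how much side product is there at the end, in percent of the substrate charged: Monday's
* how much side product is there at the end, in percent of the substrate charged: Sunday's

I write s and r for the fractions of substrate and reagent left, y for target and z for side product, both as fractions of the substrate charged.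

In Sunday's flask, y starts with a slope of 0.131 min⁻¹ and z starts flat. Step 2 consumes target at b·s·y, where b is 0.202 min⁻¹. Dividing the two rates at the charge gives the target ceiling L, the target level at which step 2 would use target as fast as step 1 makes it: 64.6%.

The target balance then reads dy/dt = b·s·(L·r/√s − y). I freeze r/√s at 1 and run a clock θ, the integral of b·s over time. This gives y = L(1 − e^−θ), z = 2L(θ − 1 + e^−θ) and s = 1 − y − z.

For Sunday's flask I try a mean s of 0.750, so θ is 0.606. That gives y = 29.4%, z = 19.6% and an end s of 51.0%, whose mean with the start is 0.755, close to the mean I tried. By this reckoning reagent in Sunday's flask ends at 0.699, so r/√s at the end is 0.978, close to the frozen value.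

A steady feed delivers its average portion at half the feed time, so I start the clock that late. Monday's flask, with the same mean s, gets 16.7%. Thursday's flask, with a mean s of 0.833, gets 11.9%. In Wednesday's flask substrate comes in by the feed, so s starts from zero, r/√s is far from 1, and my reckoning stops there. Of the three flasks I reckoned, Sunday's holds more side product than the others.

The forecast names Sunday's as leader, with 12%, 13.1%, 17.1% and 19.1% for Thursday's, Wednesday's, Monday's and Sunday's, and it holds that “a 40 s feed behaves almost exactly like batch delayed by 20 s”.

The simulation gives Sunday's as leader, with 12.0%, 13.1%, 17.1% and 19.1% in the same order.

At 4.00 min in Sunday's flask, target is made 2.22 times faster than it is used up, and L over the target standing there is 2.27.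

In a neighbour of Sunday's flask, charged with 0.082 M of reagent, L is 110%, which here is a ratio of rates, not a level in the flask. Trying a mean s of 0.667 then gives z = 26.9%. The simulation gives 23.7% of side product in this neighbour, with 29.3% of substrate left.

(The rate constants were set for the occasion; the run is a simulation.)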